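The target is (2S)-sakuranetin carrying prenyl groups at C6 and C8 of ring A, so both aryl–CH2 bonds are cut at once, leading back to a 6,8-diiodoflavanone and a prenylstannane. Ring A bears O1, 5-OH and 7-OMe, which make C6 and C8, the two CH carbons flanking C7, its only strongly nucleophilic positions; iodination therefore marks exactly the atoms to be prenylated. A single palladium-catalysed twofold Stille coupling exploits these two ring-A carbons, forging both bonds on the intact, unprotected flavanone, whose C2 stereocentre in ring C comes from (2S)-naringenin and is never touched. The coupling precursor is (2S)-6,8-diiodosakuranetin with free 5-OH and 4'-OH groups.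

Key step: step 3

Assumption: the purchased (2S)-naringenin is enantiopure; commercial lots can be partly racemic, so its ee is checked by chiral HPLC before use.

Step 1
Reactants: 1 (2S)-naringenin [(2S)-5,7,4'-trihydroxyflavanone]
Product: 2 (2S)-sakuranetin [(2S)-5,4'-dihydroxy-7-methoxyflavanone]
Conditions: MeOH, PPh3, DIAD (1.1 equiv each), THF, 0 °C → rt
Reagents that add atoms: methanol, CO
Why: Mitsunobu etherification: the betaine from PPh3 and DIAD deprotonates only the most acidic phenol, the 7-OH para to the C4 carbonyl (the 4'-OH is markedly less acidic and the 5-OH is tied up in a hydrogen bond to C4=O), and the resulting phenoxide is methylated by the methoxyphosphonium ion without any free base that could open ring C, so the C2 configuration should be retained.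

Step 2
Reactants: 2 (2S)-sakuranetin
Product: 3 (2S)-6,8-diiodosakuranetin [(2S)-5,4'-dihydroxy-6,8-diiodo-7-methoxyflavanone]
Conditions: NIS (2.1 equiv), DMF, 0 °C → rt, dark; aq. Na2S2O3 work-up
Reagents that add atoms: N-iodosuccinimide, O=C1CCC(=O)N1I
Why: Electrophilic aromatic iodination (SEAr): C6 and C8 are each ortho or para to all three oxygen donors of ring A (O1, 5-OH, 7-OMe) and should react far faster with NIS than C3'/C5' of the mono-oxygenated ring B, so two equivalents without acid catalyst should stop at the 6,8-diiodide while the neutral medium leaves C2 untouched.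

Step 3
Reactants: 3 (2S)-6,8-diiodosakuranetin; 4 tributyl(3-methylbut-2-enyl)stannane
Product: 7 (2S)-5,4'-dihydroxy-7-methoxy-6,8-diprenylflavanone (target), via 8-iodo-6-prenylsakuranetin 5 (not isolated), via 6-iodo-8-prenylsakuranetin 6 (not isolated)
Conditions: 4 (3 equiv), Pd(PPh3)4 (10 mol %), degassed amine-free DMF, 90 °C, Ar, dark; MeCN/hexane partition to remove tin, then silica gel
Reagents that add atoms: tributyl(3-methylbut-2-enyl)stannane (compound 4), CCCC[Sn](CCCC)(CCCC)CC=C(C)C
Why: Migita–Kosugi–Stille coupling run twice: Pd(0) inserts into a C(aryl)–I bond, the prenyl group passes from tin to palladium (whichever allyl terminus arrives first, the σ-allyl complexes interconvert through the η3-prenyl form), and reductive elimination gives the aryl–CH2 bond, after which the cycle repeats at the remaining iodide of 5 or 6, either of which may form first. The closest known reaction type is the Pd-catalysed coupling of aryl iodides, iodinated flavonoids included, with allyl- and prenyltributylstannanes. No ring is closed and no stereocentre is created, C2 being a spectator. The step needs linear (α) over 1,1-dimethylallyl (γ) selectivity: each arylpalladium centre has two ortho substituents (5-OH and 7-OMe at C6, 7-OMe and O1 at C8), so bond formation at the tertiary allyl terminus should be strongly disfavoured and elimination should occur from the primary σ-prenyl isomer. It also needs site fidelity and complete double coupling: the two C–I bonds installed in step 2 are the only sites open to oxidative addition, and an excess of 4 at 90 °C should carry both mono-coupled iodides through to 7. The medium holds no base, fluoride or copper salt, so the phenols stay protonated, retro-oxa-Michael opening of ring C has no trigger and the (2S) centre should survive, while the free 5-OH and 4'-OH are tolerated by the organostannane.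

Compound list
1 | (2S)-naringenin [(2S)-5,7,4'-trihydroxyflavanone] | Oc1cc(O)c2c(c1)O[C@H](c1ccc(O)cc1)CC2=O | starting material
2 | (2S)-sakuranetin [(2S)-5,4'-dihydroxy-7-methoxyflavanone] | COc1cc(O)c2c(c1)O[C@H](c1ccc(O)cc1)CC2=O | intermediate
3 | (2S)-6,8-diiodosakuranetin [(2S)-5,4'-dihydroxy-6,8-diiodo-7-methoxyflavanone] | COc1c(I)c(O)c2c(c1I)O[C@H](c1ccc(O)cc1)CC2=O | intermediate
4 | tributyl(3-methylbut-2-enyl)stannane (prenyltributyltin) | CCCC[Sn](CCCC)(CCCC)CC=C(C)C | starting material
5 | (2S)-8-iodo-6-prenylsakuranetin (mono-coupled, forms in the flask in step 3) | COc1c(CC=C(C)C)c(O)c2c(c1I)O[C@H](c1ccc(O)cc1)CC2=O | intermediate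
6 | (2S)-6-iodo-8-prenylsakuranetin (mono-coupled, forms in the flask in step 3) | COc1c(I)c(O)c2c(c1CC=C(C)C)O[C@H](c1ccc(O)cc1)CC2=O | intermediate
7 | (2S)-5,4'-dihydroxy-7-methoxy-6,8-bis(3-methylbut-2-enyl)flavanone (CNP0121058.1) | COc1c(CC=C(C)C)c(O)c2c(c1CC=C(C)C)O[C@H](c1ccc(O)cc1)CC2=O | target

Total step count: 3
Longest linear sequence: 3 steps (1 → 2 → 3 → 7)

Steps most likely to fail

Step 3 – The second coupling at the crowded, electron-rich ring-A positions may stall, with iodine lost by protodehalogenation, or part of the prenyl group may be delivered through its tertiary terminus. Fallback: setting out from 3, the same two carbons are first allylated with allyltributylstannane under Pd(PPh3)4 in DMF; the allyl group is symmetric, smaller and transfers faster, so no α/γ question arises. This should give (2S)-6,8-diallylsakuranetin F1. Olefin cross-metathesis of F1 with a large excess of 2-methyl-2-butene (Grubbs second-generation catalyst, CH2Cl2, 40 °C, sealed vessel) then converts both allyl termini into prenyl groups and returns to the route at 7.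

Step 1 – Methylation may run on to O4' or stop short, leaving mixtures of unmethylated, mono- and dimethylated material that are hard to separate. Fallback: setting out from 1, the order of events is reversed. NIS (2.1 equiv, DMF, 0 °C → rt) should give (2S)-6,8-diiodonaringenin F2, in which the two ortho iodine atoms make the 7-OH still more acidic and widen its gap to the 4'-OH. One equivalent of trimethylsilyldiazomethane in toluene/MeOH then methylates that oxygen selectively and returns to the route at 3, bypassing 2.

Step 2 – Iodination may spill over onto C3'/C5' of ring B or stop at mixed mono-iodides. Fallback: setting out from 2, the 4'-OH is silylated (TBSCl, imidazole, DMF, 0 °C; the chelated 5-OH should not react) to give (2S)-4'-O-TBS-sakuranetin F3, whose bulky silyl ether shields the ring-B ortho positions. NIS then gives (2S)-4'-O-TBS-6,8-diiodosakuranetin F4, and HF·pyridine in THF at 0 °C removes the silyl group under non-basic conditions, returning to the route at 3.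

Further compounds
F1 | step 3 | (2S)-6,8-diallylsakuranetin [(2S)-6,8-diallyl-5,4'-dihydroxy-7-methoxyflavanone] | COc1c(CC=C)c(O)c2c(c1CC=C)O[C@H](c1ccc(O)cc1)CC2=O
F2 | step 1 | (2S)-6,8-diiodonaringenin [(2S)-5,7,4'-trihydroxy-6,8-diiodoflavanone] | Oc1c(I)c(O)c2c(c1I)O[C@H](c1ccc(O)cc1)CC2=O
F3 | step 2 | (2S)-4'-O-TBS-sakuranetin [(2S)-4'-(tert-butyldimethylsilyloxy)-5-hydroxy-7-methoxyflavanone] | COc1cc(O)c2c(c1)O[C@H](c1ccc(O[Si](C)(C)C(C)(C)C)cc1)CC2=O
F4 | step 2 | (2S)-4'-O-TBS-6,8-diiodosakuranetin [(2S)-4'-(tert-butyldimethylsilyloxy)-5-hydroxy-6,8-diiodo-7-methoxyflavanone] | COc1c(I)c(O)c2c(c1I)O[C@H](c1ccc(O[Si](C)(C)C(C)(C)C)cc1)CC2=O
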